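**Plan**
Cuts: the 7-OH of coumarin A is traced back to a 7-OMe. The pyranone of coumarin A is then cut in one operation at C8a–O1, C4a–C4, C4–C3 and O1–C2, and last the O7'–CH2 bond of the aryloxyacetate is cut.
Enabling feature: in the benzene ring of coumarin A the adjacent carbons C8a and C4a carry O1 and C4, and their outer neighbours C8 and C5 are CH. C4 is a bare CH that a formamide can deliver together with O1, and C2–C3 with the ether oxygen on C3 is an aryloxyacetate unit. With O6 and O7 both as OMe, the aryne C4a≡C8a is symmetric.
Forward: coumarin B enters complete as scopoletin and O7' is alkylated. The ester becomes its silyl ketene acetal, the pyranone of coumarin A closes from aryne, DMF and ketene acetal, and the conjugated 7-OMe is cleaved last.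
Stereochemistry: the target has no stereocentre and no stereogenic double bond. The two sp3 centres that arise during ring closure vanish in the same flask.

Key step: step 3

Remark: unprimed locants refer to coumarin A (3-oxygenated, 7-hydroxylated), primed locants to coumarin B (bound through O7').
Assumption: scopoletin, methyl bromoacetate and 4,5-dimethoxy-2-(trimethylsilyl)phenyl triflate are taken as catalogue compounds.

Step 1
Reactants: 1 scopoletin (7-hydroxy-6-methoxy-2H-chromen-2-one); 2 methyl bromoacetate
Product: 4 methyl [(6-methoxy-2-oxo-2H-chromen-7-yl)oxy]acetate, via potassium phenoxide 3 (not isolated)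
Conditions: K2CO3 (1.5 equiv), acetone, reflux
Reagents that add atoms: none
Why: The 7-OH of 1, acidified by conjugation with the lactone carbonyl, is deprotonated by carbonate to 3, which displaces bromide from the unhindered α-bromo ester by SN2 (Williamson ether synthesis), while the lactone and the aryl methyl ether are inert to K2CO3 in dry acetone.

Step 2
Reactants: 4 methyl [(6-methoxy-2-oxo-2H-chromen-7-yl)oxy]acetate
Product: 6 7-{[(Z)-2-methoxy-2-(trimethylsilyloxy)ethenyl]oxy}-6-methoxy-2H-chromen-2-one, via lithium ester enolate 5 (not isolated)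
Conditions: LiN(SiMe3)2 (1.1 equiv) added to 4 + Me3SiCl (2 equiv), THF, −78 °C to 0 °C; solvent removed, dry toluene, filtered under Ar, used crude
Reagents that add atoms: chlorotrimethylsilane, C[Si](C)(C)Cl
Why: The OCH2 next to the ester is the only acidic C–H of 4, the hindered non-nucleophilic amide removes it at −78 °C to give the chelated enolate 5, and the Me3SiCl already present silylates 5 on oxygen at once (silyl ketene acetal formation under in situ quench, the standard first stage of Ireland–Claisen reactions of α-alkoxy esters), which leaves 5 no time for Claisen self-condensation or for addition to C4' or the lactone of a second molecule.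

Step 3
Reactants: 6 7-{[(Z)-2-methoxy-2-(trimethylsilyloxy)ethenyl]oxy}-6-methoxy-2H-chromen-2-one; 7 4,5-dimethoxy-2-(trimethylsilyl)phenyl trifluoromethanesulfonate; 8 N,N-dimethylformamide (reactant and solvent)
Product: 15 6,7-dimethoxy-3-[(6-methoxy-2-oxo-2H-chromen-7-yl)oxy]-2H-chromen-2-one, via 4,5-dimethoxybenzyne 9 (not isolated), via benzoxete 10 (not isolated), via ortho-quinone methide 11 (not isolated), via caesium ester enolate 12 (not isolated), via Mannich adduct 13 (not isolated), via 4-aminochromanone 14 (not isolated)
Conditions: CsF (4 equiv), dry DMF (8), 25 °C, 6 (1 equiv) and 7 (1.5 equiv) in DMF added together over 4 h, then 50 °C; 1 M HCl work-up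
Reagents that add atoms: none
Why: Fluoride attacks silicon in 7 and triflate leaves (1,2-elimination) to give aryne 9, which is trapped by the carbonyl group of the solvent 8 in a formal [2+2] addition (carbonyl O onto one aryne carbon, the resulting aryl anion onto the iminium carbon; C8a–O1 and C4a–C4) to give benzoxete 10, and 4π electrocyclic opening of 10 gives ortho-quinone methide 11, whose Me2N-bearing carbon is the future C4. Fluoride likewise desilylates 6 to enolate 12, which adds to that carbon in a Mannich sense (C4–C3) to give phenoxide 13; 13 closes the pyranone of coumarin A by 6-exo-trig acyl substitution at the ester carbonyl (O1–C2, loss of methoxide) to give 14, and E1cB loss of dimethylamine from 14, helped by the acidity of the C3–H flanked by the lactone carbonyl and the aryloxy group, gives 15. The closest known reaction type is the three-component coupling of arynes, DMF and ester-bearing carbon nucleophiles (malonates, β-keto esters, ester enolates) to coumarins by way of ortho-quinone methides, and 6 enters it as an α-aryloxy member of the nucleophile series. C3 and C4 of 13 and 14 are stereocentres only in passing and both become sp2 in the elimination, so neither facial control nor the geometry of 6 matters. Regioselectivity of the aryne addition is not needed, because 9 has a mirror plane that exchanges its two reactive carbons (H on both neighbours, OMe on both remote carbons). The selectivity that is needed is chemoselectivity, aryne to DMF ahead of 6 or 12 and enolate to 11 ahead of C4' or the lactone of coumarin B; it is secured by DMF being the solvent, by the iminium-like electrophilicity of 11, and by feeding 6 and 7 slowly to sparingly soluble CsF so that 9 and 12 stay dilute.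

Step 4
Reactants: 15 6,7-dimethoxy-3-[(6-methoxy-2-oxo-2H-chromen-7-yl)oxy]-2H-chromen-2-one
Product: 17 7-hydroxy-6-methoxy-3-[(6-methoxy-2-oxo-2H-chromen-7-yl)oxy]-2H-chromen-2-one, via sodium 7-phenoxide 16 (not isolated)
Conditions: NaSEt (2 equiv), DMF, 90 °C, stopped at consumption of 15; then 1 M HCl, 0 °C
Reagents that add atoms: none
Why: Thiolate dealkylation of aryl methyl ethers is an SN2 reaction at the methyl carbon whose rate follows the stability of the departing phenoxide, and only O7 is para to C4a and hence conjugated through C4=C3 with the C2 carbonyl, whereas O6 and O6' are ordinary anisole-type oxygens; formation of 16 then deactivates coumarin A towards a second cleavage, and reversible thiolate addition to C4' or to the lactones is undone on acidification.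

**Compound list**
1 | scopoletin (7-hydroxy-6-methoxy-2H-chromen-2-one) | COc1cc2ccc(=O)oc2cc1O | starting material
2 | methyl bromoacetate | COC(=O)CBr | starting material
3 | potassium 6-methoxy-2-oxo-2H-chromen-7-olate | [K+].COc1cc2ccc(=O)oc2cc1[O-] | intermediate
4 | methyl [(6-methoxy-2-oxo-2H-chromen-7-yl)oxy]acetate | COC(=O)COc1cc2oc(=O)ccc2cc1OC | intermediate
5 | chelated lithium enolate of 4 (O–Li and aryloxy group on the same side of C=C) | [Li+].CO/C([O-])=C/Oc1cc2oc(=O)ccc2cc1OC | intermediate
6 | 7-{[(Z)-2-methoxy-2-(trimethylsilyloxy)ethenyl]oxy}-6-methoxy-2H-chromen-2-one (trimethylsilyl ketene acetal of 4; the geometry has no consequence) | CO/C(O[Si](C)(C)C)=C/Oc1cc2oc(=O)ccc2cc1OC | intermediate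
7 | 4,5-dimethoxy-2-(trimethylsilyl)phenyl trifluoromethanesulfonate | COc1cc(OS(=O)(=O)C(F)(F)F)c(cc1OC)[Si](C)(C)C | starting material
8 | N,N-dimethylformamide | CN(C)C=O | starting material
9 | 4,5-dimethoxybenzyne (1,2-didehydro-4,5-dimethoxybenzene) | COC1=CC#CC=C1OC | intermediate
10 | 3,4-dimethoxy-N,N-dimethyl-7-oxabicyclo[4.2.0]octa-1,3,5-trien-8-amine (benzoxete) | CN(C)C1Oc2cc(OC)c(OC)cc12 | intermediate
11 | 6-[(dimethylamino)methylidene]-3,4-dimethoxycyclohexa-2,4-dien-1-one (geometry not defined) | CN(C)C=C1C=C(OC)C(OC)=CC1=O | intermediate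
12 | caesium enolate of 4 | [Cs+].COC([O-])=COc1cc2oc(=O)ccc2cc1OC | intermediate
13 | caesium 2-{1-(dimethylamino)-3-methoxy-2-[(6-methoxy-2-oxo-2H-chromen-7-yl)oxy]-3-oxopropyl}-4,5-dimethoxyphenolate (diastereomer mixture, both centres lost later) | [Cs+].COC(=O)C(Oc1cc2oc(=O)ccc2cc1OC)C(N(C)C)c1cc(OC)c(OC)cc1[O-] | intermediate
14 | 4-(dimethylamino)-6,7-dimethoxy-3-[(6-methoxy-2-oxo-2H-chromen-7-yl)oxy]-3,4-dihydro-2H-chromen-2-one (diastereomer mixture, both centres lost later) | CN(C)C1C(Oc2cc3oc(=O)ccc3cc2OC)C(=O)Oc2cc(OC)c(OC)cc12 | intermediate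
15 | 6,7-dimethoxy-3-[(6-methoxy-2-oxo-2H-chromen-7-yl)oxy]-2H-chromen-2-one | COc1cc2cc(Oc3cc4oc(=O)ccc4cc3OC)c(=O)oc2cc1OC | intermediate
16 | sodium 6-methoxy-3-[(6-methoxy-2-oxo-2H-chromen-7-yl)oxy]-2-oxo-2H-chromen-7-olate | [Na+].COc1cc2cc(Oc3cc4oc(=O)ccc4cc3OC)c(=O)oc2cc1[O-] | intermediate
17 | 7-hydroxy-6-methoxy-3-[(6-methoxy-2-oxo-2H-chromen-7-yl)oxy]-2H-chromen-2-one | COc1cc2cc(Oc3cc4oc(=O)ccc4cc3OC)c(=O)oc2cc1O | target

Total step count: 4
Longest linear sequence: 4 steps (1 → 4 → 6 → 15 → 17)

**Steps most likely to fail**

1. Step 3.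
- Risk: the electron-rich ketene acetal or the free enolate may intercept the aryne ([2+2] addition or α-arylation) before DMF does. The enolate may be protonated by traces of water or add to C4' of coumarin B. The sequence may also stall before dimethylamine is lost.
- Fallback (sets out from 4, comes back at 15): saponification of 4 with LiOH in THF/H2O followed by acidification, which also re-closes any opened lactone of coumarin B, should give [(6-methoxy-2-oxo-2H-chromen-7-yl)oxy]acetic acid F1. A Perkin condensation of F1 with purchased 2-hydroxy-4,5-dimethoxybenzaldehyde (Ac2O, NaOAc, 140 °C) is the classical entry to 3-aryloxycoumarins. It forms C3=C4 by aldol condensation of the mixed anhydride and O1–C2 by lactonisation, and should deliver 15.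

2. Step 4.
- Risk: discrimination between the three methyl ethers may be insufficient, cleavage may continue at O6 or O6', or the thiolate may attack C7' at the ipso position and break the diaryl ether.
- Fallback (sets out from 6, comes back at 17): the 6/7 distinction is moved to a free catechol, where acidity decides.
- Under the conditions of step 3, 6, 8 and purchased 6-(trimethylsilyl)-1,3-benzodioxol-5-yl triflate, again a symmetric aryne source, should give 7-[(6-methoxy-2-oxo-2H-chromen-7-yl)oxy]-6H-[1,3]dioxolo[4,5-g]chromen-6-one F2.
- BCl3 in CH2Cl2 at 0 °C cleaves methylenedioxy groups in preference to unchelated methyl ethers and should give 6,7-dihydroxy-3-[(6-methoxy-2-oxo-2H-chromen-7-yl)oxy]-2H-chromen-2-one F3.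
- One equivalent each of K2CO3 and BnBr in DMF should alkylate the more acidic 7-OH, as in esculetin, to give 7-(benzyloxy)-6-hydroxy-3-[(6-methoxy-2-oxo-2H-chromen-7-yl)oxy]-2H-chromen-2-one F4.
- MeI and K2CO3 in acetone should give 7-(benzyloxy)-6-methoxy-3-[(6-methoxy-2-oxo-2H-chromen-7-yl)oxy]-2H-chromen-2-one F5.
- Hydrogenolysis (H2 at 1 atm, Pd/C, EtOAc/THF) should then release 17.

3. Step 2.
- Risk: the lithium enolate may self-condense or add to C4' before it is silylated, silylation may occur partly on carbon, and the trimethylsilyl acetal may hydrolyse back to the ester during handling.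
- Fallback (sets out from 4, comes back at 15): no metal enolate is generated at all. Soft enolisation with tBuMe2SiOTf and Et3N in CH2Cl2 (0 °C to 25 °C) activates the ester carbonyl by the silyl triflate and deprotonates with the amine.
- This should give 7-{[(Z)-2-(tert-butyldimethylsilyloxy)-2-methoxyethenyl]oxy}-6-methoxy-2H-chromen-2-one F6, an acetal sturdy enough for a quick bicarbonate wash and storage.
- F6 takes the place of 6 in step 3. CsF cleaves its Si–O bond more slowly, which keeps the enolate concentration lower still, and the sequence ends at 15.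

**Further compounds**
F1 | step 3 | [(6-methoxy-2-oxo-2H-chromen-7-yl)oxy]acetic acid | OC(=O)COc1cc2oc(=O)ccc2cc1OC
F2 | step 4 | 7-[(6-methoxy-2-oxo-2H-chromen-7-yl)oxy]-6H-[1,3]dioxolo[4,5-g]chromen-6-one | COc1cc2ccc(=O)oc2cc1Oc1cc2cc3OCOc3cc2oc1=O
F3 | step 4 | 6,7-dihydroxy-3-[(6-methoxy-2-oxo-2H-chromen-7-yl)oxy]-2H-chromen-2-one | COc1cc2ccc(=O)oc2cc1Oc1cc2cc(O)c(O)cc2oc1=O
F4 | step 4 | 7-(benzyloxy)-6-hydroxy-3-[(6-methoxy-2-oxo-2H-chromen-7-yl)oxy]-2H-chromen-2-one | COc1cc2ccc(=O)oc2cc1Oc1cc2cc(O)c(OCc3ccccc3)cc2oc1=O
F5 | step 4 | 7-(benzyloxy)-6-methoxy-3-[(6-methoxy-2-oxo-2H-chromen-7-yl)oxy]-2H-chromen-2-one | COc1cc2ccc(=O)oc2cc1Oc1cc2cc(OC)c(OCc3ccccc3)cc2oc1=O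
F6 | step 2 | 7-{[(Z)-2-(tert-butyldimethylsilyloxy)-2-methoxyethenyl]oxy}-6-methoxy-2H-chromen-2-one (one geometric isomer drawn) | CO/C(O[Si](C)(C)C(C)(C)C)=C/Oc1cc2oc(=O)ccc2cc1OC
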